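## The problem

Target 16 is 3,5-dihydroxy-2-(4-methoxyphenyl)-7-[(3-methylbut-2-en-1-yl)oxy]-4H-chromen-4-one, a flat flavonol with no stereocentre. The task is therefore regiochemistry and order of events, not stereocontrol. Ring A carries oxygen on C5, C7 and C8a, and these three oxygens must end in three different states: free phenol, prenyl ether and ring oxygen O1. The fourth oxygen, the enolic 3-OH of ring C, sits at a carbon that the usual chalcone-to-flavone chemistry leaves as C–H, so it has to be installed on purpose. The prenyl aryl ether is the fragile group. Acids cleave or cyclise it, zerovalent palladium ionises it, hydrogenation removes it, and halogens, peracids, dioxiranes and quinones attack its alkene. It should come late and be followed only by base and a mild nucleophilic oxidant. The polyphenolic intermediates and the 3-hydroxychromenone are also air-sensitive in hot base. The enabling feature is that ring A is a phloroglucinol acylated at C4a by C4. Read as a chain, C5–C6–C7–C8–C8a–C4a has oxygen on every second carbon, which is a 1,3,5-triketone that a polyketide-type Claisen condensation can fold. Once ring A exists, the hydrogen bond from 5-OH to the C4 carbonyl separates O5 from O7 without protecting groups.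

## Retrosynthesis

**C3–O bond (16 ⇒ 13).** The C3–O bond is cut last, through boronate 15 and the 3-lithio species 14. Leaving C3 as C–H lets rings A and C come from the simple chalcone–flavone manifold. Alkaline peroxide oxidation of chalcone 9 (Algar–Flynn–Oyamada) would be shorter, but a 6'-oxygenated chalcone is diverted to aurones. Dioxirane epoxidation of 13 would hit the prenyl alkene. The forward step must metalate C3 of a lithium 5-phenoxide and oxidise the C–B bond with a peroxide that is not a peracid.

**O7–CH2 bond (13 ⇒ 11 + 12).** The prenyl group is removed next, giving acacetin 11 and prenyl bromide 12. Prenylating earlier, at chalcone 9 or flavanone 10, would expose the alkene to the iodine used for dehydrogenation, and 9 has three free phenols. In 11 the 5-OH is chelated and only the 7-OH is acidic and free. The forward step is a mono-O-alkylation.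

**O1–C2 bond and the C2=C3 unsaturation (11 ⇒ 9).** Ring C is opened to chalcone 9 through racemic flavanone 10. This is the natural relationship between chalcone and flavone and costs one operation. The forward step needs oxa-Michael closure and dehydrogenation without halogenating the electron-rich ring A.

**C4a–C5 bond, ring A (9 ⇒ 7).** This is the strategic cut, passing through the non-aromatic triketone 8. The neighbouring cut at C4a–C4, a Friedel–Crafts acylation of a phloroglucinol, needs phenol protection and fights O-acylation. Cutting C4a–C5 removes ring A altogether. Precursor 7 is an open chain whose only ring is ring B, and its three carbonyls at C3, C5 and C7 plus the ester carbon become the oxygen pattern of ring A. The forward reaction must choose Claisen closure over the other folding modes of the chain.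

**C6–C7 bond of the chain (7 ⇒ 2 + 5).** The chain is cut between the terminal methyl carbon of diketo ester 2 and the cinnamoyl carbonyl of Weinreb amide 5, via trianion 6. Against carboxylation of a preformed triketone, this cut splits the chain into two halves of similar size. It also uses the most nucleophilic carbanion of the polyanion. The forward step needs 1,2-addition without conjugate addition or over-addition, which the N-methoxy-N-methyl amide provides.

**Feedstocks (2 ⇒ 1; 5 ⇒ 3).** Diketo ester 2 comes from dehydroacetic acid 1 by lactone opening and loss of the acetyl group. Amide 5 comes from (E)-4-methoxycinnamic acid 3 through acyl imidazole 4. Both are one-step operations on bulk chemicals.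

## Roads not taken

**Alternative 1:** Aryne insertion into a carboxylic acid C–O bond, cutting C8a–O1 and C4a–C4.
- Forward key step: fluoride releases 3,5-bis(benzyloxy)benzyne from silyl triflate A2. The carboxylate of benzyloxyacetic acid A3 adds at the aryne carbon remote from the flanking benzyloxy group. The aryl anion then takes the acyl group from oxygen to carbon, giving the ortho-hydroxyaryl ketone A1.
- Merits: the flanking alkoxy group dictates the regiochemistry. A1 already carries the future C3 oxygen, so no late C–H oxidation is needed. It is a 2-hydroxyphenyl ketone ready for aroylation, acyl shift and cyclodehydration to the flavonol skeleton.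
- Weak points: A2 needs a multistep preparation. Simple protonation of the hindered aryl anion competes with the acyl shift. All oxygens wear the same benzyl group, so after annulation the benzyl ethers fall together. The prenyl group cannot pass through hydrogenolysis and must be placed last on a compound with both 3-OH and 7-OH free.
- Comparison: this road is better in carrying the C3 oxygen from the start. The chosen plan sets against it bulk starting materials, no protecting groups, a hydrogen-bond distinction between O5 and O7 in 11, and a prenylation with only one reactive hydroxyl.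

**Alternative 2:** Three-component carbonylative ketone arylation, cutting C4a–C4 and C4–C3.
- Forward key step: aryl iodide A5, one carbon from the gas phase and the enolate of alkoxy ketone A6 are joined by palladium catalysis to the racemic tris-MOM diketone A4. No ring closes.
- Merits: it is the most convergent road. A4 holds every carbon, the prenyl ether and the C3 oxygen. Acetal removal and cyclodehydration would finish the synthesis, so the count from the fragments would be lower than in the chosen plan.
- Weak points: A5 is electron-rich and doubly ortho-substituted, so oxidative addition and capture of the hindered acyl palladium are slow. Its aryl prenyl ether is an allylic electrophile that zerovalent palladium can ionise. A4 is more acidic than A6 and can bind the catalyst or be O-acylated. The closing acid treatment meets the acid-labile prenyl ether. A5 and A6 each need several steps.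
- Comparison: this road is better in convergence and in avoiding C3 oxidation. The chosen plan keeps transition metals and acid away from the prenyl ether and needs no protecting groups.

**Alternative 3:** Ring C closed by enolate SNAr, cutting O1–C8a.
- Forward key step: the anisyl-side enolate oxygen of difluoro diketone A8 displaces one of two equivalent ortho fluorides, giving the 5-fluorochromenone A7.
- Merits: the symmetry of the difluoroaryl ketone removes any regiochemical question. The ortho carbonyl activates the displacement and the C3 oxygen is in place. This ring closure is probably more dependable than the chosen key step, which has several competing cyclisation modes.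
- Weak points: A7 has fluorine where the target has the 5-hydroxyl. A second substitution by an oxygen nucleophile is needed, and it competes with attack at C2 and ring opening of the chromenone. The acetal on O3 must then be removed with acid in the presence of the prenyl ether. A8 requires a fluorinated aromatic building block and a crossed acylation.
- Comparison: the chosen plan has every ring A oxygen correct from the moment the ring forms, with no fluorine-to-oxygen exchange and no acid after prenylation. It pays for this with a less predictable ring closure at 7.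

Key step: step 4

Assumption: the poly-β-carbonyl compounds 2, 7 and 8 are drawn as keto tautomers although they exist largely as enols or metal enolates, and flavanone 10 is racemic.

## Route

Step 1
Reactants: 1 dehydroacetic acid (3-acetyl-6-methyl-2H-pyran-2,4(3H)-dione)
Product: 2 methyl 3,5-dioxohexanoate
Conditions: Mg(OMe)2 (2 equiv), MeOH, reflux; then cold 2 M HCl
Reagents that add atoms: methanol, CO (delivered as magnesium methoxide, CO[Mg]OC)
Why: Methoxide opens the lactone and the resulting 2-acetyl-3,5-dioxo ester loses its acetyl group by retro-Claisen cleavage; the magnesium chelate of 2 resists further cleavage, a known deacetylative ring opening of dehydroacetic acid.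

Step 2
Reactants: 3 (E)-4-methoxycinnamic acid
Product: 5 (E)-N-methoxy-3-(4-methoxyphenyl)-N-methylprop-2-enamide, via acyl imidazole 4 (not isolated)
Conditions: CDI (1,1'-carbonyldiimidazole), CH2Cl2, rt; then MeNH(OMe)·HCl, rt
Reagents that add atoms: N,O-dimethylhydroxylamine hydrochloride, CNOC.Cl; 1,1'-carbonyldiimidazole, O=C(n1ccnc1)n1ccnc1 (its imidazole is carried only in intermediate 4)
Why: Activation of the acid as acyl imidazole 4 and aminolysis is the standard Weinreb amide synthesis; the E alkene is not touched.

Step 3
Reactants: 2 methyl 3,5-dioxohexanoate (1.3 equiv); 5 (E)-N-methoxy-3-(4-methoxyphenyl)-N-methylprop-2-enamide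
Product: 7 methyl (E)-9-(4-methoxyphenyl)-3,5,7-trioxonon-8-enoate, via trilithium trianion 6 (not isolated)
Conditions: LiN(iPr)2 (3.2 equiv per 2), THF, −78 → 0 °C; then 5, −78 → −20 °C; cold 1 M HCl
Reagents that add atoms: lithium diisopropylamide, [Li]N(C(C)C)C(C)C (lithium in intermediate 6 only)
Why: Polyanion C-acylation: the terminal methyl carbanion of 6 is formed last, is least stabilised and so reacts first, adding 1,2 to the amide carbonyl. The N-methoxy-N-methyl chelate holds the adduct until the quench, so the new ketone never meets excess carbanion, and the hard carbanion together with the donor-substituted cinnamoyl amide disfavours conjugate addition.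

Step 4
Reactants: 7 methyl (E)-9-(4-methoxyphenyl)-3,5,7-trioxonon-8-enoate
Product: 9 (E)-3-(4-methoxyphenyl)-1-(2,4,6-trihydroxyphenyl)prop-2-en-1-one ((E)-2',4',6'-trihydroxy-4-methoxychalcone), via cyclohexanetrione tautomer 8 (not isolated)
Conditions: Mg(OMe)2 (4 equiv), MeOH, 25 → 60 °C, N2; then 1 M HCl, 0 °C, rapid isolation
Reagents that add atoms: none
Why: Mg(OMe)2 turns 7 into a magnesium-chelated polyenolate; the carbanion at chain carbon C6, flanked by the C5 and C7 carbonyls, adds to the ester carbonyl C1 and methoxide leaves, forming the C4a–C5 bond (flavonoid numbering) and closing ring A as triketone 8. The closure is 6-exo-trig and is allowed for either enolate description of C6. 8 enolises at once to the aromatic phloroglucinol, and deprotonation of the new phenols makes the step irreversible. The closest known reaction is the base-mediated Claisen (Dieckmann-type) cyclisation of 3,5,7-triketo esters to acylphloroglucinols, the laboratory counterpart of chalcone synthase. No stereocentre is formed and the E alkene is a spectator. The step needs Claisen closure to beat aldol closure of C2 onto C7 (a resorcylate), lactonisation of the C5 enol oxygen onto C1 (a 4-hydroxy-2-pyrone), conjugate addition to C9 and retro-Claisen cleavage of the chain. Magnesium chelation keeps C3, C5 and C7 as enolates, so C7 is a poor electrophile, further weakened by conjugation with the anisylvinyl group, and the β-diketone units resist methoxide cleavage. Methoxide matched to the methyl ester avoids hydrolysis to the acid, which would open the aldol–decarboxylation path, and the para-methoxy donor deactivates C9 as a Michael acceptor.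

Step 5
Reactants: 9 (E)-3-(4-methoxyphenyl)-1-(2,4,6-trihydroxyphenyl)prop-2-en-1-one
Product: 11 5,7-dihydroxy-2-(4-methoxyphenyl)-4H-chromen-4-one (acacetin), via racemic flavanone 10 (not isolated)
Conditions: pyridine, 90 °C; then I2 (1.1 equiv), 90–95 °C; aq Na2S2O3, dilute HCl
Reagents that add atoms: none
Why: Base-catalysed 6-endo-trig oxa-Michael addition of the 2'-hydroxyl (chalcone–flavanone isomerisation) gives 10, whose C2 stereocentre is erased when iodine in pyridine iodinates C3 through the enol and HI is eliminated. This I2/pyridine dehydrogenation is established for 5,7-dihydroxyflavanones.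

Step 6
Reactants: 11 5,7-dihydroxy-2-(4-methoxyphenyl)-4H-chromen-4-one; 12 prenyl bromide (1-bromo-3-methylbut-2-ene, 1.1 equiv)
Product: 13 5-hydroxy-2-(4-methoxyphenyl)-7-[(3-methylbut-2-en-1-yl)oxy]-4H-chromen-4-one
Conditions: K2CO3 (1.5 equiv), acetone, reflux
Reagents that add atoms: none
Why: Williamson etherification by SN2 at the primary allylic carbon. The 7-OH is the acidic, unchelated phenol, while the 5-OH is held in a hydrogen bond to the C4 carbonyl and stays free with one equivalent of bromide.

Step 7
Reactants: 13 5-hydroxy-2-(4-methoxyphenyl)-7-[(3-methylbut-2-en-1-yl)oxy]-4H-chromen-4-one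
Product: 16 3,5-dihydroxy-2-(4-methoxyphenyl)-7-[(3-methylbut-2-en-1-yl)oxy]-4H-chromen-4-one (target), via 3-lithio lithium phenoxide 14 (not isolated), via dimethyl 3-boronate 15 (not isolated)
Conditions: LiN(iPr)2 (3.5 equiv), THF, −78 °C; B(OMe)3 (5 equiv), −78 → 0 °C; 30% H2O2, 0 °C; aq Na2S2O3, 1 M HCl
Reagents that add atoms: hydrogen peroxide, OO; trimethyl borate, COB(OC)OC (in intermediate 15 only); lithium diisopropylamide, [Li]N(C(C)C)C(C)C (lithium in intermediates 14 and 15 only)
Why: C3 lithiation of a flavone by a lithium amide at −78 °C, borylation and peroxide oxidation of the C–B bond with 1,2-shift to oxygen is a known flavone-to-flavonol conversion, with the 5-hydroxyl carried as its lithium salt. The low temperature keeps 14 from fragmenting, and hydrogen peroxide without a peracid leaves the prenyl alkene alone.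

## Compound list

1 | dehydroacetic acid (3-acetyl-6-methyl-2H-pyran-2,4(3H)-dione) | CC(=O)C1C(=O)C=C(C)OC1=O | starting material
2 | methyl 3,5-dioxohexanoate | COC(=O)CC(=O)CC(C)=O | intermediate
3 | (E)-4-methoxycinnamic acid | COc1ccc(/C=C/C(=O)O)cc1 | starting material
4 | (E)-1-(1H-imidazol-1-yl)-3-(4-methoxyphenyl)prop-2-en-1-one | COc1ccc(/C=C/C(=O)n2ccnc2)cc1 | intermediate (not isolated)
5 | (E)-N-methoxy-3-(4-methoxyphenyl)-N-methylprop-2-enamide | COc1ccc(/C=C/C(=O)N(C)OC)cc1 | intermediate
6 | trilithium trianion of methyl 3,5-dioxohexanoate (deprotonated at C2, C4 and C6) | [Li+].[Li+].[Li+].C=C([O-])C=C([O-])C=C([O-])OC | intermediate (not isolated)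
7 | methyl (E)-9-(4-methoxyphenyl)-3,5,7-trioxonon-8-enoate | COC(=O)CC(=O)CC(=O)CC(=O)/C=C/c1ccc(OC)cc1 | intermediate
8 | 2-[(E)-3-(4-methoxyphenyl)prop-2-enoyl]cyclohexane-1,3,5-trione | COc1ccc(/C=C/C(=O)C2C(=O)CC(=O)CC2=O)cc1 | intermediate (not isolated)
9 | (E)-3-(4-methoxyphenyl)-1-(2,4,6-trihydroxyphenyl)prop-2-en-1-one | COc1ccc(/C=C/C(=O)c2c(O)cc(O)cc2O)cc1 | intermediate
10 | racemic 5,7-dihydroxy-2-(4-methoxyphenyl)chroman-4-one (isosakuranetin) | COc1ccc(C2CC(=O)c3c(O)cc(O)cc3O2)cc1 | intermediate (not isolated)
11 | 5,7-dihydroxy-2-(4-methoxyphenyl)-4H-chromen-4-one (acacetin) | COc1ccc(-c2cc(=O)c3c(O)cc(O)cc3o2)cc1 | intermediate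
12 | prenyl bromide (1-bromo-3-methylbut-2-ene) | CC(C)=CCBr | starting material
13 | 5-hydroxy-2-(4-methoxyphenyl)-7-[(3-methylbut-2-en-1-yl)oxy]-4H-chromen-4-one | COc1ccc(-c2cc(=O)c3c(O)cc(OCC=C(C)C)cc3o2)cc1 | intermediate
14 | lithium 3-lithio-2-(4-methoxyphenyl)-7-[(3-methylbut-2-en-1-yl)oxy]-4-oxo-4H-chromen-5-olate | [Li]c1c(-c2ccc(OC)cc2)oc2cc(OCC=C(C)C)cc(O[Li])c2c1=O | intermediate (not isolated)
15 | lithium 3-(dimethoxyboryl)-2-(4-methoxyphenyl)-7-[(3-methylbut-2-en-1-yl)oxy]-4-oxo-4H-chromen-5-olate | COB(OC)c1c(-c2ccc(OC)cc2)oc2cc(OCC=C(C)C)cc(O[Li])c2c1=O | intermediate (not isolated)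
16 | 3,5-dihydroxy-2-(4-methoxyphenyl)-7-[(3-methylbut-2-en-1-yl)oxy]-4H-chromen-4-one | COc1ccc(-c2oc3cc(OCC=C(C)C)cc(O)c3c(=O)c2O)cc1 | target

## Step count and risks

Total step count: 7. Longest linear sequence: 6 steps (steps 1, 3, 4, 5, 6, 7 from 1, or equally steps 2 to 7 from 3).

**Step 4 (key step).** The chain may fold in the wrong register. The possible failures are aldol closure of C2 onto C7 with dehydration, lactonisation to a pyrone, conjugate addition into the enone, or cleavage of the chain by methoxide. Early oxa-Michael closure of the product on acidification is harmless, because step 5 passes through 10 anyway. The fallback buys ring A instead of building it and sets out from amide 5. Commercial phloroglucinol F1 is converted with MOMCl and iPr2NEt into 1,3,5-tris(methoxymethoxy)benzene F2. F2 is lithiated between two acetal oxygens with n-BuLi in THF at 0 °C to 2,4,6-tris(methoxymethoxy)phenyllithium F3. F3 adds 1,2 to 5 to give (E)-3-(4-methoxyphenyl)-1-[2,4,6-tris(methoxymethoxy)phenyl]prop-2-en-1-one F4. HCl in methanol removes the three acetals and the route is rejoined at 9.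

**Step 3.** Trianion formation may be incomplete, so that a dianion reacts at C4 or on oxygen. Self-condensation of 2 or conjugate addition to the cinnamoyl unit may also intrude. The fallback masks the diketo ester as a pyrone with only two acidic sites and sets out from 1. Hot 90% H2SO4 deacetylates 1 to 4-hydroxy-6-methyl-2H-pyran-2-one F5. Two equivalents of LiN(iPr)2 give the dilithium dianion of F5, F6. F6 is acylated at the methyl carbon by 5 to 4-hydroxy-6-[(E)-4-(4-methoxyphenyl)-2-oxobut-3-en-1-yl]-2H-pyran-2-one F7. Mg(OMe)2 in methanol opens the pyrone of F7, as it opens 1 in step 1, and the route is rejoined at 7 in the flask of step 4.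

**Step 7.** Metalation at C3 of the phenoxide may be incomplete. Lithio species 14 may fragment to an alkynyl ketone phenoxide on warming. The prenyl ether may be deprotonated next to oxygen and rearrange. The peroxide step may over-oxidise the flavonol or epoxidise the alkene. The fallback oxidises C3 before the prenyl group is present and sets out from 11.
- BnBr and K2CO3 in DMF at 80 °C give 5,7-bis(benzyloxy)-2-(4-methoxyphenyl)-4H-chromen-4-one F8.
- Dimethyldioxirane epoxidises the 2,3-double bond to racemic 5,7-bis(benzyloxy)-2-(4-methoxyphenyl)-2,3-epoxychroman-4-one F9.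
- Catalytic p-TsOH opens F9 to 5,7-bis(benzyloxy)-3-hydroxy-2-(4-methoxyphenyl)-4H-chromen-4-one F10.
- Hydrogenolysis with H2 over palladium on carbon gives 3,5,7-trihydroxy-2-(4-methoxyphenyl)-4H-chromen-4-one F11.
- One equivalent of 12 with K2CO3 in acetone alkylates the most acidic, unchelated 7-OH and the route is rejoined at 16.

The weak point of this detour is that the 7-OH is distinguished from the 3-OH by acidity alone.

**Step 5.** Iodine may substitute ring A at C6 or C8, most readily if chalcone 9 has not fully isomerised before iodine is added. The fallback removes the free phenols and the halogen–phenol contact and sets out from 9. NaOAc in refluxing ethanol closes 9 to 10, which is isolated. Ac2O in pyridine gives racemic 5,7-diacetoxy-2-(4-methoxyphenyl)chroman-4-one F12. N-bromosuccinimide with benzoyl peroxide brominates the benzylic C2 position by a radical path, and loss of HBr gives 5,7-diacetoxy-2-(4-methoxyphenyl)-4H-chromen-4-one F13. K2CO3 in methanol removes the acetates and the route is rejoined at 11.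

## Further compounds

F1 | step 4 | phloroglucinol (benzene-1,3,5-triol, purchased) | Oc1cc(O)cc(O)c1
F2 | step 4 | 1,3,5-tris(methoxymethoxy)benzene | COCOc1cc(OCOC)cc(OCOC)c1
F3 | step 4 | 2,4,6-tris(methoxymethoxy)phenyllithium | [Li]c1c(OCOC)cc(OCOC)cc1OCOC
F4 | step 4 | (E)-3-(4-methoxyphenyl)-1-[2,4,6-tris(methoxymethoxy)phenyl]prop-2-en-1-one | COCOc1cc(OCOC)c(C(=O)/C=C/c2ccc(OC)cc2)c(OCOC)c1
F5 | step 3 | 4-hydroxy-6-methyl-2H-pyran-2-one | Cc1cc(O)cc(=O)o1
F6 | step 3 | dilithium dianion of 4-hydroxy-6-methyl-2H-pyran-2-one (4-oxide and 6-methylene carbanion) | [Li+].[Li+].[CH2-]c1cc([O-])cc(=O)o1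
F7 | step 3 | 4-hydroxy-6-[(E)-4-(4-methoxyphenyl)-2-oxobut-3-en-1-yl]-2H-pyran-2-one | COc1ccc(/C=C/C(=O)Cc2cc(O)cc(=O)o2)cc1
F8 | step 7 | 5,7-bis(benzyloxy)-2-(4-methoxyphenyl)-4H-chromen-4-one | COc1ccc(-c2cc(=O)c3c(OCc4ccccc4)cc(OCc4ccccc4)cc3o2)cc1
F9 | step 7 | racemic 5,7-bis(benzyloxy)-2-(4-methoxyphenyl)-2,3-epoxychroman-4-one | COc1ccc(C23OC2C(=O)c2c(OCc4ccccc4)cc(OCc4ccccc4)cc2O3)cc1
F10 | step 7 | 5,7-bis(benzyloxy)-3-hydroxy-2-(4-methoxyphenyl)-4H-chromen-4-one | COc1ccc(-c2oc3cc(OCc4ccccc4)cc(OCc4ccccc4)c3c(=O)c2O)cc1
F11 | step 7 | 3,5,7-trihydroxy-2-(4-methoxyphenyl)-4H-chromen-4-one | COc1ccc(-c2oc3cc(O)cc(O)c3c(=O)c2O)cc1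
F12 | step 5 | racemic 5,7-diacetoxy-2-(4-methoxyphenyl)chroman-4-one | COc1ccc(C2CC(=O)c3c(OC(C)=O)cc(OC(C)=O)cc3O2)cc1
F13 | step 5 | 5,7-diacetoxy-2-(4-methoxyphenyl)-4H-chromen-4-one | COc1ccc(-c2cc(=O)c3c(OC(C)=O)cc(OC(C)=O)cc3o2)cc1
A1 | alternative 1 | 2-(benzyloxy)-1-[2,4-bis(benzyloxy)-6-hydroxyphenyl]ethanone | O=C(COCc1ccccc1)c1c(O)cc(OCc2ccccc2)cc1OCc1ccccc1
A2 | alternative 1 | 3,5-bis(benzyloxy)-2-(trimethylsilyl)phenyl trifluoromethanesulfonate | C[Si](C)(C)c1c(OCc2ccccc2)cc(OCc2ccccc2)cc1OS(=O)(=O)C(F)(F)F
A3 | alternative 1 | 2-(benzyloxy)acetic acid | O=C(O)COCc1ccccc1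
A4 | alternative 2 | racemic 1-[2,6-bis(methoxymethoxy)-4-[(3-methylbut-2-en-1-yl)oxy]phenyl]-2-(methoxymethoxy)-3-(4-methoxyphenyl)propane-1,3-dione | COCOC(C(=O)c1ccc(OC)cc1)C(=O)c1c(OCOC)cc(OCC=C(C)C)cc1OCOC
A5 | alternative 2 | 2-iodo-1,3-bis(methoxymethoxy)-5-[(3-methylbut-2-en-1-yl)oxy]benzene | COCOc1cc(OCC=C(C)C)cc(OCOC)c1I
A6 | alternative 2 | 2-(methoxymethoxy)-1-(4-methoxyphenyl)ethan-1-one | COCOCC(=O)c1ccc(OC)cc1
A7 | alternative 3 | 5-fluoro-3-(methoxymethoxy)-2-(4-methoxyphenyl)-7-[(3-methylbut-2-en-1-yl)oxy]-4H-chromen-4-one | COCOc1c(-c2ccc(OC)cc2)oc2cc(OCC=C(C)C)cc(F)c2c1=O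
A8 | alternative 3 | racemic 1-[2,6-difluoro-4-[(3-methylbut-2-en-1-yl)oxy]phenyl]-2-(methoxymethoxy)-3-(4-methoxyphenyl)propane-1,3-dione | COCOC(C(=O)c1ccc(OC)cc1)C(=O)c1c(F)cc(OCC=C(C)C)cc1F
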